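The runs stem from a simulated flask from invented constants.

- I was to say what stands in the teal flask at 30 h. I had its readings up to 12.0 h, and an earlier grey flask followed to 30.0 h.

the same everywhere: E 0.020 M; X 20 mol%
- teal: Z 4 equiv (fed, over 50 min); Q 6 mM; the very flask that is asked about, followed so far; the fed solution adds 1.0 times the starting volume
- grey: Z 4 equiv (fed, over 50 min); Q 3 mM; run made earlier; the fed solution adds 1.0 times the starting volume
- flask: Z 4.00 equiv (fed, over 50 min); Q 6.00 mM; the fed solution adds 1.0 times the starting volume; time 30 h

- teal (time / h: G / %, E / %): 2.50: 0, 99.1; 5.00: 1.9, 96.6; 8.00: 6.3, 94.4; 10.0: 6.7, 93.0; 12.0: 9.9, 91.7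
- grey (time / h: G / %, E / %): 2.50: 0.1, 99.3; 5.00: 0.3, 95.8; 8.00: 5.7, 93.8; 15.0: 12.0, 84.2; 30.0: 26.8, 71.9

(standard deviation of a reading: 1 percentage point)

- every charge counts on the volume at the start, and the solution that is fed holds the whole dose
- on the list of suspects stand: Z + X -> D; Z + Q -> J; E + D -> L; L -> X + G

- amount of G in the flask at 30 h, in percent of the E charged
- amount of E in the flask at 30 h, in percent of the E charged

- The bench rule for a reagent in excess is to call its concentration constant, so that E decays as one exponential (pseudo-first-order).
- The grey flask fell from E 93.8% at 8.00 h to 71.9% at 30.0 h, and these two readings, with their scatter, give the time for E to shrink by a factor e, its time constant τ: 82.7 h. I skipped the earlier readings, where G trailed the loss of E.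
- The feed of 50 min is short beside τ, so I treated c_Z as present from the start.
- To carry τ over to teal I compared the charges: the extra Q in teal can take 3.75% of the Z charged, so I kept τ unchanged.
- The border comes from a ratio with no time in it. If each E, Q and X in the teal flask takes one Z, the claims reach at most 37.5% of the Z charged, and a run toward that share is where I stop trusting a constant τ.
- From teal's 91.7% at 12.0 h, τ gives E 73.8% at 30 h. Counting lost E as G gives G 26.2%, and the claims on Z in the teal flask then stand at most at 19.1%, less than the border.
- The forecast gave G 24% and E 75%, and said of Q “it should have a small effect”.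
- The flask gave G 26.0% and E 72.7%, so my E stood 1.1 percentage points high.

    Z + X → D (k = 4.80 × 10⁻⁴ L mol⁻¹ s⁻¹)
    Z + Q → J (k = 0.00110 L mol⁻¹ s⁻¹)
    E + D → L (k = 0.0120 L mol⁻¹ s⁻¹)
    L → X + G (k = 2.00 × 10⁻⁴ s⁻¹)

- I used τ again on the same flask read at 3.0 d: from 72.7% at 30 h, it gives E 43.8%. That flask held E 38.3%, less than I reckoned, with G 60.6%. Between those two times E fell with a time constant of 65.7 h, shorter than τ, and at the later time Z stood at 76.0% of its charge.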